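**Plan**
- Retrosynthesis: the C6 carboxyl is cut first (aryl triflate, then phenol), which turns ring A into a locally C2-symmetric 3,5-dioxygenated aryl group on C4. Ring B is then cut at C1–C8a and C2–C3 in one retro-annulation, to methyl acrylate (C2, C1, C20) and a primary iodide at C3. Last, C4–C4a is cut to (S)-citronellal and an aryl cation equivalent.
- Enabling feature: C6 and C8 of ring A are meta to each other around C7–H. With oxygen on both, the two ortho carbons of the aryl group are equivalent, and each is ortho to one oxygen and para to the other, so a C1 radical can close ring B in only one way. C1 carries an oxidised carbon (C20, the acrylate carbonyl) and C2/C3 are bare methylenes.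
- Forward order: aryl–C4 bond (α-arylation of citronellal), ring B by radical addition/aromatic substitution, then C20 reduction, O-demethylation, acetylation, C6 triflation and carbonylation.
- Stereochemistry: C11 comes from (S)-citronellal, C4 from catalyst-controlled α-arylation, C1 from 1,4-induction by C4 during ring closure (trans).

Key step: step 4

Remark: locants follow the tetralin core of the target (C1 bears the acetoxymethyl carbon C20, C4 the side chain with methine C11, C6 the carboxyl, C8 the hydroxyl; ring A is the arene, ring B the carbocycle); commercial (S)-citronellal is taken as enantiopure.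

**Step 1**
Reactants: 1 3,5-dimethoxyphenylboronic acid; 2 (diacetoxyiodo)mesitylene
Product: 3 (3,5-dimethoxyphenyl)(2,4,6-trimethylphenyl)iodonium trifluoromethanesulfonate
Conditions: TfOH (1.1 equiv), CH2Cl2, −30 °C → rt; precipitation with Et2O
Reagents that add atoms: trifluoromethanesulfonic acid, OS(=O)(=O)C(F)(F)F
Why: Boron-to-iodine aryl transfer from an arylboronic acid to an acid-activated trivalent iodine diacetate gives the unsymmetrical diaryliodonium salt at the ipso carbon (known diaryliodonium synthesis); mesityl serves as the non-transferring group in step 2.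

**Step 2**
Reactants: 4 (S)-citronellal; 3 (3,5-dimethoxyphenyl)(2,4,6-trimethylphenyl)iodonium trifluoromethanesulfonate
Product: 6 (2S,3S)-2-(3,5-dimethoxyphenyl)-3,7-dimethyloct-6-en-1-ol, via arylated aldehyde 5 (not isolated)
Conditions: CuBr (10 mol%), (2R,5R)-5-benzyl-2-tert-butyl-3-methylimidazolidin-4-one·Cl3CCO2H (10 mol%), NaHCO3, PhMe/Et2O 2:1, 23 °C; then NaBH4, MeOH, 0 °C
Reagents that add atoms: none
Why: Organocatalytic enantioselective α-arylation of an aldehyde with a diaryliodonium salt under CuBr/chiral amine catalysis: the enamine of 4 should attack an aryl–copper species (trivalent copper, less hindered aryl transferred) on the face opposite the catalyst benzyl group, which sets C2 as S under catalyst control (the mirror-image catalyst is the remedy if the sense proves opposite), C3 is carried over from 4, and immediate NaBH4 reduction protects the labile α-aryl aldehyde from epimerisation.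

**Step 3**
Reactants: 6 (2S,3S)-2-(3,5-dimethoxyphenyl)-3,7-dimethyloct-6-en-1-ol
Product: 7 1-[(2S,3S)-1-iodo-3,7-dimethyloct-6-en-2-yl]-3,5-dimethoxybenzene
Conditions: PPh3, imidazole, I2, CH2Cl2, 0 °C → rt
Reagents that add atoms: iodine, II
Why: Appel-type iodination of a primary alcohol through the alkoxyphosphonium salt; no stereocentre is touched.

**Step 4**
Reactants: 7 1-[(2S,3S)-1-iodo-3,7-dimethyloct-6-en-2-yl]-3,5-dimethoxybenzene; 8 methyl acrylate
Product: 9 methyl (1R,4S)-6,8-dimethoxy-4-[(2S)-6-methylhept-5-en-2-yl]-1,2,3,4-tetrahydronaphthalene-1-carboxylate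
Conditions: 10-phenylphenothiazine (5 mol%), 8 (5 equiv, ca. 0.5 M), 2,6-lutidine (2 equiv), MeCN (degassed), 390 nm LED, rt
Reagents that add atoms: none
Why: Proposed new method: photoexcited 10-phenylphenothiazine, a strong excited-state reductant, should cleave the unactivated C–I bond of 7 by dissociative electron transfer; the primary C3 radical is trapped by methyl acrylate (Giese addition, C2–C3 bond) faster than it can cyclise onto the remote trisubstituted alkene because the acrylate is kept near 0.5 M. The resulting electrophilic α-ester radical at C1 then attacks the electron-rich aryl ring (C1–C8a bond), and the cyclohexadienyl radical is oxidised by the phenothiazine radical cation and deprotonated by 2,6-lutidine, which closes a redox-neutral cycle. The closest known reaction types are photoredox radical addition/homolytic aromatic substitution cascades (alkyl radical plus N-arylacrylamide to oxindoles), the oxidative annulation of benzylmalonyl radicals with alkenes to tetralins, and the phenothiazine-photocatalysed reduction of unactivated alkyl iodides; new is an unactivated primary iodide whose own aryl group is the radical trap. Ring B closes in the 6-endo (ortho-attack) mode of homolytic aromatic substitution; 5-exo ipso attack is reversible and unproductive. C1 is set by the C4 stereocentre: in the half-chair transition state the side chain sits pseudoaxial to avoid the peri C5–H and the ester sits pseudoaxial to avoid the peri C8 methoxy group, which places them trans (1R,4S). Regioselectivity needs no control because the two ortho carbons of the 3,5-dimethoxyphenyl group are equivalent, each ortho to one methoxy and para to the other, which also matches the polarity of the electrophilic radical.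

**Step 5**
Reactants: 9 methyl (1R,4S)-6,8-dimethoxy-4-[(2S)-6-methylhept-5-en-2-yl]-1,2,3,4-tetrahydronaphthalene-1-carboxylate
Product: 10 [(1R,4S)-6,8-dimethoxy-4-[(2S)-6-methylhept-5-en-2-yl]-1,2,3,4-tetrahydronaphthalen-1-yl]methanol
Conditions: LiAlH4, THF, 0 °C; aqueous work-up
Reagents that add atoms: none
Why: Hydride reduction of the ester to the primary alcohol brings C20 to its final oxidation level and removes the epimerisable α-hydrogen at C1.

**Step 6**
Reactants: 10 [(1R,4S)-6,8-dimethoxy-4-[(2S)-6-methylhept-5-en-2-yl]-1,2,3,4-tetrahydronaphthalen-1-yl]methanol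
Product: 11 (5S,8R)-8-(hydroxymethyl)-5-[(2S)-6-methylhept-5-en-2-yl]-5,6,7,8-tetrahydronaphthalene-1,3-diol
Conditions: MeMgI (8 equiv), Et2O removed, neat, 160 °C; then aq. NH4Cl/HCl
Reagents that add atoms: none
Why: Grignard-mediated O-demethylation in the melt should cleave both aryl methyl ethers while sparing the trisubstituted alkene, as established for resorcinol dimethyl ethers bearing terpenoid alkenes; the alcohol is carried as its magnesium alkoxide.

**Step 7**
Reactants: 11 (5S,8R)-8-(hydroxymethyl)-5-[(2S)-6-methylhept-5-en-2-yl]-5,6,7,8-tetrahydronaphthalene-1,3-diol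
Product: 12 [(1R,4S)-6,8-dihydroxy-4-[(2S)-6-methylhept-5-en-2-yl]-1,2,3,4-tetrahydronaphthalen-1-yl]methyl acetate
Conditions: Novozym 435 (immobilised Candida antarctica lipase B), vinyl acetate (3 equiv), MTBE, 35 °C
Reagents that add atoms: vinyl acetate, C=COC(C)=O
Why: Lipase-catalysed transesterification should acylate the primary aliphatic alcohol and leave both phenols free (enzymatic chemoselective acetylation, made irreversible by loss of acetaldehyde).

**Step 8**
Reactants: 12 [(1R,4S)-6,8-dihydroxy-4-[(2S)-6-methylhept-5-en-2-yl]-1,2,3,4-tetrahydronaphthalen-1-yl]methyl acetate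
Product: 13 [(1R,4S)-8-hydroxy-4-[(2S)-6-methylhept-5-en-2-yl]-6-(trifluoromethanesulfonyloxy)-1,2,3,4-tetrahydronaphthalen-1-yl]methyl acetate
Conditions: PhNTf2 (1.0 equiv), K2CO3, acetone, 0 °C
Reagents that add atoms: N-phenylbis(trifluoromethanesulfonimide), O=S(=O)(N(c1ccccc1)S(=O)(=O)C(F)(F)F)C(F)(F)F
Why: Sterically controlled mono-triflation of a phenol: the C6 hydroxyl has two free ortho positions, whereas the C8 hydroxyl is flanked by C1 with its pseudoaxial acetoxymethyl group, so one equivalent of the bulky triflimide should react at C6.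

**Step 9**
Reactants: 13 [(1R,4S)-8-hydroxy-4-[(2S)-6-methylhept-5-en-2-yl]-6-(trifluoromethanesulfonyloxy)-1,2,3,4-tetrahydronaphthalen-1-yl]methyl acetate
Product: 15 (5R,8S)-5-(acetoxymethyl)-4-hydroxy-8-[(2S)-6-methylhept-5-en-2-yl]-5,6,7,8-tetrahydronaphthalene-2-carboxylic acid (target), via mixed anhydride 14 (not isolated)
Conditions: Pd(OAc)2 (5 mol%), dppf (10 mol%), KOAc (4 equiv), CO (1 atm), DMSO, 60 °C; then H2O, dilute HCl
Reagents that add atoms: carbon monoxide, [C-]#[O+]; potassium acetate, CC(=O)[O-].[K+]
Why: Palladium-catalysed hydroxycarbonylation of an aryl triflate (oxidative addition to zerovalent palladium, CO insertion, capture of the acyl complex by acetate, hydrolysis of the mixed anhydride on work-up); the acetate buffer should leave the primary acetate, the phenol and the alkene untouched.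

**Compound list**
1 | 3,5-dimethoxyphenylboronic acid | COc1cc(OC)cc(c1)B(O)O | starting material
2 | (diacetoxyiodo)mesitylene | CC(=O)OI(OC(C)=O)c1c(C)cc(C)cc1C | starting material
3 | (3,5-dimethoxyphenyl)(2,4,6-trimethylphenyl)iodonium trifluoromethanesulfonate | COc1cc(OC)cc(c1)[I+]c1c(C)cc(C)cc1C.[O-]S(=O)(=O)C(F)(F)F | intermediate
4 | (S)-citronellal, (3S)-3,7-dimethyloct-6-enal | C[C@@H](CCC=C(C)C)CC=O | starting material
5 | (2S,3S)-2-(3,5-dimethoxyphenyl)-3,7-dimethyloct-6-enal (not isolated) | O=C[C@@H]([C@@H](C)CCC=C(C)C)c1cc(OC)cc(OC)c1 | intermediate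
6 | (2S,3S)-2-(3,5-dimethoxyphenyl)-3,7-dimethyloct-6-en-1-ol | OC[C@@H]([C@@H](C)CCC=C(C)C)c1cc(OC)cc(OC)c1 | intermediate
7 | 1-[(2S,3S)-1-iodo-3,7-dimethyloct-6-en-2-yl]-3,5-dimethoxybenzene | IC[C@@H]([C@@H](C)CCC=C(C)C)c1cc(OC)cc(OC)c1 | intermediate
8 | methyl acrylate | C=CC(=O)OC | starting material
9 | methyl (1R,4S)-6,8-dimethoxy-4-[(2S)-6-methylhept-5-en-2-yl]-1,2,3,4-tetrahydronaphthalene-1-carboxylate | COC(=O)[C@@H]1CC[C@@H]([C@@H](C)CCC=C(C)C)c2cc(OC)cc(OC)c21 | intermediate
10 | [(1R,4S)-6,8-dimethoxy-4-[(2S)-6-methylhept-5-en-2-yl]-1,2,3,4-tetrahydronaphthalen-1-yl]methanol | OC[C@@H]1CC[C@@H]([C@@H](C)CCC=C(C)C)c2cc(OC)cc(OC)c21 | intermediate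
11 | (5S,8R)-8-(hydroxymethyl)-5-[(2S)-6-methylhept-5-en-2-yl]-5,6,7,8-tetrahydronaphthalene-1,3-diol | OC[C@@H]1CC[C@@H]([C@@H](C)CCC=C(C)C)c2cc(O)cc(O)c21 | intermediate
12 | [(1R,4S)-6,8-dihydroxy-4-[(2S)-6-methylhept-5-en-2-yl]-1,2,3,4-tetrahydronaphthalen-1-yl]methyl acetate | CC(=O)OC[C@@H]1CC[C@@H]([C@@H](C)CCC=C(C)C)c2cc(O)cc(O)c21 | intermediate
13 | [(1R,4S)-8-hydroxy-4-[(2S)-6-methylhept-5-en-2-yl]-6-(trifluoromethanesulfonyloxy)-1,2,3,4-tetrahydronaphthalen-1-yl]methyl acetate | CC(=O)OC[C@@H]1CC[C@@H]([C@@H](C)CCC=C(C)C)c2cc(OS(=O)(=O)C(F)(F)F)cc(O)c21 | intermediate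
14 | acetic (5R,8S)-5-(acetoxymethyl)-4-hydroxy-8-[(2S)-6-methylhept-5-en-2-yl]-5,6,7,8-tetrahydronaphthalene-2-carboxylic anhydride (not isolated) | CC(=O)OC[C@@H]1CC[C@@H]([C@@H](C)CCC=C(C)C)c2cc(C(=O)OC(C)=O)cc(O)c21 | intermediate
15 | (5R,8S)-5-(acetoxymethyl)-4-hydroxy-8-[(2S)-6-methylhept-5-en-2-yl]-5,6,7,8-tetrahydronaphthalene-2-carboxylic acid | CC(=O)OC[C@@H]1CC[C@@H]([C@@H](C)CCC=C(C)C)c2cc(C(=O)O)cc(O)c21 | target

**Step count and risks**
Total steps: 9. Longest linear sequence: 9 steps (1 → 15; (S)-citronellal enters at step 2).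

Steps most likely to fail:

1. Step 4 (proposed new method). The α-ester radical may telomerise with acrylate before it closes onto the arene, the C3 radical may cyclise 6-exo onto the side-chain alkene or undergo 1,5-hydrogen transfer, and the 1,4-induction at C1 may be weak. The fallback uses known chemistry, sets out from 7 and returns at 10, bypassing steps 4 and 5. Iodide 7 is converted into its Grignard reagent (Mg, THF) and added under CuI catalysis to the terminal epoxide carbon of (R)-epichlorohydrin, giving the chlorohydrin (2R,5S,6S)-1-chloro-5-(3,5-dimethoxyphenyl)-6,10-dimethylundec-9-en-2-ol F1. NaOH closes this to the epoxide (2R)-2-[(3S,4S)-3-(3,5-dimethoxyphenyl)-4,8-dimethylnon-7-en-1-yl]oxirane F2. SnCl4 in CH2Cl2 at −78 °C should then trigger a 6-exo epoxy–arene (Friedel–Crafts) cyclisation at the internal epoxide carbon with inversion, giving alcohol 10 with C1 fixed by the epichlorohydrin stereocentre and not by 1,4-induction.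

2. Step 8. Discrimination between the two phenols may be insufficient, leading to mixtures of C6, C8 and bis-triflates. The fallback sets out from 9 and returns at 13, and differentiates the phenols by ring formation across the peri positions instead of by sterics. Ester 9 is heated with excess NaSEt in DMF at 150 °C, which cleaves both aryl methyl ethers and the methyl ester; acidification gives (1R,4S)-6,8-dihydroxy-4-[(2S)-6-methylhept-5-en-2-yl]-1,2,3,4-tetrahydronaphthalene-1-carboxylic acid F3. TsOH in toluene closes the five-membered lactone between the C1 carboxyl and the C8 hydroxyl, (2aR,5S)-7-hydroxy-5-[(2S)-6-methylhept-5-en-2-yl]-2a,3,4,5-tetrahydro-2H-naphtho[1,8-bc]furan-2-one F4, in which only the C6 hydroxyl is free. Tf2O/2,6-lutidine at −78 °C (kept cold and brief to avoid epimerising the lactone α-carbon) gives (2aR,5S)-5-[(2S)-6-methylhept-5-en-2-yl]-2-oxo-2a,3,4,5-tetrahydro-2H-naphtho[1,8-bc]furan-7-yl trifluoromethanesulfonate F5. LiBH4 in THF at 0 °C opens the lactone to [(1R,4S)-8-hydroxy-4-[(2S)-6-methylhept-5-en-2-yl]-6-(trifluoromethanesulfonyloxy)-1,2,3,4-tetrahydronaphthalen-1-yl]methanol F6, and lipase acetylation as in step 7 gives 13.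

3. Step 2. Facial control in the aryl transfer to the β-branched enamine may be incomplete, or aldehyde 5 may epimerise before reduction. The fallback sets out from 4 and returns at 6, and moves the stereo-determining event from the arylation to the reduction. Palladium-catalysed α-arylation of 4 with 1-bromo-3,5-dimethoxybenzene (Pd(OAc)2, rac-BINAP, Cs2CO3, dioxane, 80 °C) gives aldehyde 5 together with its C2 epimer (2R,3S)-2-(3,5-dimethoxyphenyl)-3,7-dimethyloct-6-enal F7 as an interconverting mixture. This mixture is hydrogenated under dynamic kinetic resolution with a RuCl2(SDP)(DPEN) catalyst of the enantiomeric series that reduces the 2S aldehyde faster (KOtBu, iPrOH, H2); the base equilibrates C2 while the carbonyl-selective catalyst leaves the alkene alone, and the product is 6.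

**Further compounds**
F1 | step 4 | (2R,5S,6S)-1-chloro-5-(3,5-dimethoxyphenyl)-6,10-dimethylundec-9-en-2-ol | ClC[C@H](O)CC[C@@H]([C@@H](C)CCC=C(C)C)c1cc(OC)cc(OC)c1
F2 | step 4 | (2R)-2-[(3S,4S)-3-(3,5-dimethoxyphenyl)-4,8-dimethylnon-7-en-1-yl]oxirane | C1O[C@@H]1CC[C@@H]([C@@H](C)CCC=C(C)C)c1cc(OC)cc(OC)c1
F3 | step 8 | (1R,4S)-6,8-dihydroxy-4-[(2S)-6-methylhept-5-en-2-yl]-1,2,3,4-tetrahydronaphthalene-1-carboxylic acid | OC(=O)[C@@H]1CC[C@@H]([C@@H](C)CCC=C(C)C)c2cc(O)cc(O)c21
F4 | step 8 | (2aR,5S)-7-hydroxy-5-[(2S)-6-methylhept-5-en-2-yl]-2a,3,4,5-tetrahydro-2H-naphtho[1,8-bc]furan-2-one | O=C1Oc2cc(O)cc3c2[C@H]1CC[C@H]3[C@@H](C)CCC=C(C)C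
F5 | step 8 | (2aR,5S)-5-[(2S)-6-methylhept-5-en-2-yl]-2-oxo-2a,3,4,5-tetrahydro-2H-naphtho[1,8-bc]furan-7-yl trifluoromethanesulfonate | O=C1Oc2cc(OS(=O)(=O)C(F)(F)F)cc3c2[C@H]1CC[C@H]3[C@@H](C)CCC=C(C)C
F6 | step 8 | [(1R,4S)-8-hydroxy-4-[(2S)-6-methylhept-5-en-2-yl]-6-(trifluoromethanesulfonyloxy)-1,2,3,4-tetrahydronaphthalen-1-yl]methanol | OC[C@@H]1CC[C@@H]([C@@H](C)CCC=C(C)C)c2cc(OS(=O)(=O)C(F)(F)F)cc(O)c21
F7 | step 2 | (2R,3S)-2-(3,5-dimethoxyphenyl)-3,7-dimethyloct-6-enal | O=C[C@H]([C@@H](C)CCC=C(C)C)c1cc(OC)cc(OC)c1
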